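**Retrosynthetic overview**

1. The central oxazole is read as an oxidised N-acyltryptamine. Its C5–C4–N3 unit is the Cβ–Cα–N chain on indole C3, and its C2 and O1 are the carbonyl carbon and oxygen of a 5-bromopyrrole-2-carboxamide.
2. Key disconnection: the oxazole O1–C5 bond together with the C4=C5 unsaturation. In the forward direction a DDQ double dehydrogenative cyclisation (hydride abstraction from the indole-activated Cβ–H, capture by the amide oxygen, second dehydrogenation) turns the open-chain amide into the oxazole. No preformed oxazole, ketone or cross-coupling is needed.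
3. The amide comes from 6-bromo-4-methoxytryptamine and 5-bromo-1H-pyrrole-2-carboxylic acid. The tryptamine comes from a one-pot reductive C3-alkylation of 6-bromo-4-methoxyindole with phthalimidoacetaldehyde diethyl acetal, followed by hydrazinolysis.
4. Ring order: the indole and pyrrole rings are bought with both bromine atoms and the methoxy group in place. The oxazole is the only ring formed, in the last step.

Key step: step 4

Remark: the target has no stereocentre and no configurationally stable axis, so it is achiral and no enantiocontrol is required; 6-bromo-4-methoxy-1H-indole, phthalimidoacetaldehyde diethyl acetal and 5-bromo-1H-pyrrole-2-carboxylic acid are taken as catalogue compounds.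

**Route**

Step 1
Reactants: 1 6-bromo-4-methoxy-1H-indole; 2 2-(2,2-diethoxyethyl)isoindoline-1,3-dione (phthalimidoacetaldehyde diethyl acetal)
Product: 4 2-[2-(6-bromo-4-methoxy-1H-indol-3-yl)ethyl]isoindoline-1,3-dione, via C3 α-ethoxyalkyl adduct 3 (not isolated)
Conditions: Et3SiH (3 equiv), TFA (5 equiv), CH2Cl2, 0 °C → rt
Reagents that add atoms: none
Why: Acid-promoted reductive C3-alkylation of an indole with an N-protected aminoacetaldehyde acetal (Friedel–Crafts alkylation followed by ionic hydrogenation): TFA ionises the acetal to an oxocarbenium ion that is attacked by the most nucleophilic indole carbon C3, adduct 3 ionises again to a 3-alkylideneindoleninium ion, and Et3SiH delivers hydride to it, while the phthalimide, aryl bromide and methyl ether are inert.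

Step 2
Reactants: 4 2-[2-(6-bromo-4-methoxy-1H-indol-3-yl)ethyl]isoindoline-1,3-dione
Product: 6 2-(6-bromo-4-methoxy-1H-indol-3-yl)ethan-1-amine, via ring-opened acyl hydrazide 5 (not isolated)
Conditions: N2H4·H2O (5 equiv), EtOH, reflux; filter off the precipitate
Reagents that add atoms: none
Why: Ing–Manske hydrazinolysis, in which hydrazine opens the imide to hydrazide 5, which closes to insoluble phthalhydrazide and releases the primary amine under conditions that leave the aryl bromide and the indole untouched.

Step 3
Reactants: 6 2-(6-bromo-4-methoxy-1H-indol-3-yl)ethan-1-amine; 7 5-bromo-1H-pyrrole-2-carboxylic acid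
Product: 9 5-bromo-N-[2-(6-bromo-4-methoxy-1H-indol-3-yl)ethyl]-1H-pyrrole-2-carboxamide, via HOBt active ester 8 (not isolated)
Conditions: DIC (1.2 equiv), HOBt (1.2 equiv), DMF, 0 °C → rt, dark
Reagents that add atoms: none
Why: Carbodiimide/HOBt amide coupling, in which the primary aliphatic amine is far more nucleophilic than the indole or pyrrole N–H, so active ester 8 should be acylated only at the side-chain nitrogen under neutral conditions that spare the sensitive 2-bromopyrrole.

Step 4
Reactants: 9 5-bromo-N-[2-(6-bromo-4-methoxy-1H-indol-3-yl)ethyl]-1H-pyrrole-2-carboxamide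
Product: 12 6-bromo-3-[2-(5-bromo-1H-pyrrol-2-yl)-1,3-oxazol-5-yl]-4-methoxy-1H-indole, via 3-alkylidene-3H-indole 10 (not isolated), via indolyl oxazoline 11 (not isolated)
Conditions: DDQ (2.1 equiv), dry THF (dilute), 4 Å MS, Ar, 0 °C → reflux
Reagents that add atoms: none
Why: DDQ forms a charge-transfer complex with the electron-rich 4-methoxyindole and abstracts hydride from the C3-bound CH2 (activated through C2=C3 by the N1 lone pair) to give 3-alkylidene-3H-indole 10 (as its N-protonated ion), whose exocyclic carbon is attacked by the amide oxygen to form the O1–C5 bond and oxazoline 11; the C5–H of 11 is still indol-3-yl-activated and now also α-oxygenated, so a second equivalent of DDQ removes hydride there and loss of the C4 proton gives the aromatic oxazole. The closest known reaction type is the DDQ oxidative cyclisation of N-acyltryptamines and N-acyltryptophan esters to 5-(indol-3-yl)oxazoles. The oxazole closes in a 5-exo-trig mode (amide O onto the exocyclic C=C carbon of 10) from the ground-state Z-amide, in which the oxygen is syn to the N–CH2 chain. No stereocentre is set, since C5 of 11 is a transient racemic centre that the second dehydrogenation removes. The step needs (i) site selectivity for the side-chain C–H, secured because the 4-methoxyindole is the most easily oxidised π-system while the pyrrole is deactivated by its carbonyl group and bromine, (ii) capture by the amide oxygen and not by water or the pyrrole nitrogen, secured by dry THF with molecular sieves and by the preference of the neutral amide oxygen in a five-membered closure over the poorly nucleophilic pyrrole N–H in a six-membered closure that would need the E-amide, and (iii) no over-oxidation of the product, secured by using only slightly more than two equivalents of DDQ.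

**Compound list**

1 | 6-bromo-4-methoxy-1H-indole | COc1cc(Br)cc2[nH]ccc12 | starting material
2 | 2-(2,2-diethoxyethyl)isoindoline-1,3-dione (phthalimidoacetaldehyde diethyl acetal) | CCOC(CN1C(=O)c2ccccc2C1=O)OCC | starting material
3 | 2-[2-(6-bromo-4-methoxy-1H-indol-3-yl)-2-ethoxyethyl]isoindoline-1,3-dione (C3 α-ethoxyalkyl adduct, racemic, not isolated) | CCOC(CN1C(=O)c2ccccc2C1=O)c1c[nH]c2cc(Br)cc(OC)c12 | intermediate
4 | 2-[2-(6-bromo-4-methoxy-1H-indol-3-yl)ethyl]isoindoline-1,3-dione | COc1cc(Br)cc2[nH]cc(CCN3C(=O)c4ccccc4C3=O)c12 | intermediate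
5 | N-[2-(6-bromo-4-methoxy-1H-indol-3-yl)ethyl]-2-(hydrazinecarbonyl)benzamide (ring-opened acyl hydrazide, not isolated) | COc1cc(Br)cc2[nH]cc(CCNC(=O)c3ccccc3C(=O)NN)c12 | intermediate
6 | 2-(6-bromo-4-methoxy-1H-indol-3-yl)ethan-1-amine | COc1cc(Br)cc2[nH]cc(CCN)c12 | intermediate
7 | 5-bromo-1H-pyrrole-2-carboxylic acid | OC(=O)c1ccc(Br)[nH]1 | starting material
8 | 1H-benzotriazol-1-yl 5-bromo-1H-pyrrole-2-carboxylate (HOBt active ester, not isolated) | O=C(On1nnc2ccccc12)c1ccc(Br)[nH]1 | intermediate
9 | 5-bromo-N-[2-(6-bromo-4-methoxy-1H-indol-3-yl)ethyl]-1H-pyrrole-2-carboxamide | COc1cc(Br)cc2[nH]cc(CCNC(=O)c3ccc(Br)[nH]3)c12 | intermediate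
10 | 5-bromo-N-[2-(6-bromo-4-methoxy-3H-indol-3-ylidene)ethyl]-1H-pyrrole-2-carboxamide (3-alkylidene-3H-indole, alkene geometry undefined, not isolated) | COc1cc(Br)cc2N=CC(=CCNC(=O)c3ccc(Br)[nH]3)c12 | intermediate
11 | 6-bromo-3-[2-(5-bromo-1H-pyrrol-2-yl)-4,5-dihydro-1,3-oxazol-5-yl]-4-methoxy-1H-indole (indolyl oxazoline, racemic, not isolated) | COc1cc(Br)cc2[nH]cc(C3CN=C(c4ccc(Br)[nH]4)O3)c12 | intermediate
12 | 6-bromo-3-[2-(5-bromo-1H-pyrrol-2-yl)-1,3-oxazol-5-yl]-4-methoxy-1H-indole | COc1cc(Br)cc2[nH]cc(-c3cnc(-c4ccc(Br)[nH]4)o3)c12 | target

**Step count and risk**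

Total step count: 4. Longest linear sequence: 4 (1 → 4 → 6 → 9 → 12).

Steps most likely to fail:

Step 4 (key step). What may go wrong: the alkylideneindolenine may be captured by adventitious water or by the pyrrole nitrogen and not by the amide oxygen, and the electron-rich product may be over-oxidised by DDQ. Fallback, from 9 back to 12: water capture is made the intended path. DDQ (2.2 equiv) in THF–H2O 9:1 at 0 °C → rt should oxidise the side-chain CH2 to the ketone, a known conversion of 3-alkylindoles into 3-acylindoles, and give 5-bromo-N-[2-(6-bromo-4-methoxy-1H-indol-3-yl)-2-oxoethyl]-1H-pyrrole-2-carboxamide F1. A Robinson–Gabriel cyclodehydration of this keto amide (POCl3, 25–60 °C, or PPh3/C2Cl6/Et3N in MeCN) then closes the oxazole and gives 12 without exposing the product to the oxidant.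

Step 1. What may go wrong: over-reduction of the indole C2=C3 bond to the indoline by Et3SiH/TFA, addition of a second indole to the alkylideneindoleninium ion, or acid-induced oligomerisation of the electron-rich indole. Fallback, from 1 back to 6, replacing steps 1 and 2: condensation of 1 with 1-(dimethylamino)-2-nitroethylene in TFA/CH2Cl2 at 0 °C (addition–elimination at C3) should give (E)-6-bromo-4-methoxy-3-(2-nitroethenyl)-1H-indole F2. NaBH4 in THF/MeOH then reduces the conjugated C=C bond to give 6-bromo-4-methoxy-3-(2-nitroethyl)-1H-indole F3. Zn dust in aqueous HCl/MeOH reduces the nitro group without touching the aryl bromide and gives tryptamine 6.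

Step 3. What may go wrong: the activated 5-bromopyrrole acid may decompose (decarboxylation, self-acylation at the pyrrole nitrogen) before the amine intercepts it. Fallback, from 6 back to 9: the amine is activated in place of the acid. Amine 6 and the stable, commercial methyl 5-bromo-1H-pyrrole-2-carboxylate are combined with AlMe3 (excess, to cover the two N–H groups) in toluene/CH2Cl2 at 0 °C → 60 °C (Weinreb-type aminolysis of an ester) to give 9 directly. No new isolated compound arises.

**Further compounds**

F1 | step 4 | 5-bromo-N-[2-(6-bromo-4-methoxy-1H-indol-3-yl)-2-oxoethyl]-1H-pyrrole-2-carboxamide | COc1cc(Br)cc2[nH]cc(C(=O)CNC(=O)c3ccc(Br)[nH]3)c12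
F2 | step 1 | (E)-6-bromo-4-methoxy-3-(2-nitroethenyl)-1H-indole | COc1cc(Br)cc2[nH]cc(/C=C/[N+](=O)[O-])c12
F3 | step 1 | 6-bromo-4-methoxy-3-(2-nitroethyl)-1H-indole | COc1cc(Br)cc2[nH]cc(CC[N+](=O)[O-])c12
F0 | step 3 | none | none
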